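If a catalyst leaves each cycle unchanged, the plain way to audit a flask is to count turnovers: target made per free catalyst charged. These are the minutes of a short meeting on the ash run, which repeats elm's charge.

common to all: free catalyst 0.0400 M
- elm: substrate 0.400 M; reagent 0.320 M
- oak: substrate 0.160 M; reagent 0.0800 M
- birch: substrate 0.200 M; reagent 0.320 M
- alder: substrate 0.400 M; reagent 0.960 M
- ash: substrate 0.400 M; reagent 0.320 M; time 14 h

- elm run (time / h: [target] / M): 0.70: 0.0605; 1.4: 0.0992; 2.1: 0.1312; 2.8: 0.1524; 3.5: 0.1672; 4.2: 0.1779; 4.9: 0.1858; 5.6: 0.1894
- oak run (time / h: [target] / M): 0.70: 0.0054; 1.4: 0.0106; 2.1: 0.0184; 2.8: 0.0235; 3.5: 0.0279; 4.2: 0.0302; 4.9: 0.0279; 5.6: 0.0330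
- birch run (time / h: [target] / M): 0.70: 0.0329; 1.4: 0.0541; 2.1: 0.0762; 2.8: 0.0869; 3.5: 0.0938; 4.2: 0.0992; 4.9: 0.1069; 5.6: 0.1127
- alder run (time / h: [target] / M): 0.70: 0.1217; 1.4: 0.1931; 2.1: 0.2494; 2.8: 0.2744; 3.5: 0.2907; 4.2: 0.2970; 4.9: 0.3016; 5.6: 0.2987

(each reading ± 0.002 M)

- Overall: substrate + reagent -> target, with free catalyst as catalyst.
- Constant volume, constant temperature.
- The analysis sees a species whether free or bound.
- An order is taken over about fifteen percent of the charge, up and down.

1. apparent order in [substrate] of the starting rate, round the charge of the elm run (the rate where two percent of its substrate have turned into target) (one fixed amount of target, the same in the runs compared)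
2. apparent order in [reagent] of the starting rate, round the charge of the elm run (the rate where two percent of its substrate have turned into target)
3. target in the ash run at 14 h, as a share of the substrate charged

The chair put elm's turnover ceiling at 8.00: the charge of the limiting reagent over the free catalyst charged. In elm that limiting reagent is the reagent itself, at 0.320 M.

The analyst read elm's average pace up to its first reading as 2.16 h⁻¹, divided the ceiling by it and got a time constant of 3.70 h. A first-order lag with that constant gives 6.24 turnovers at 5.6 h. Elm's reading there is lower, at 4.74 turnovers.

The chair added that alder, whose limiting reagent is the substrate, has a ceiling of 10.0. Its last two readings differ by 0.00290 M, against a scatter of 0.002 M per reading.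

The secretary's own reckoning held ash near elm's last count, at 47.4% of the substrate.

The author of the forecast gave 0.87 for the substrate order, 0.93 for the reagent order and 50% for ash, arguing that “Elm's tail extrapolates to about 0.20 M”. That share stands above the secretary's.

The simulation gives orders of 1.0 in substrate and 0.85 in reagent, and 42.2% for ash at 14 h.

    2 free catalyst ⇌ catalyst dimer, settled at all times (180.0 L mol⁻¹)
    catalyst dimer + substrate + reagent → target + catalyst dimer (64.08 L² mol⁻² h⁻¹)
    free catalyst + reagent ⇌ idle catalyst-reagent complex, settled at all times (2.190 L mol⁻¹)
    target → decomposed product (0.05184 h⁻¹)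

At 14 h ash stands at 4.22 turnovers, against the ceiling of 8.00 that its charge shares with elm. The same ash run with decomposition taken away reaches 71.9%, or 7.19 turnovers, which is 89.9% of that ceiling. So ash stands lower by 30 percentage points because of the loss of target to decomposed product, a drain with a time constant of 19.3 h. Counted the same way, alder's last reading is 7.47 turnovers, 74.7% of its ceiling.

The data were generated by integration for an exercise; the scatter is artificial.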